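**Strategy.** In labdane numbering the oxocane (O1, C8, C9, C11, C12, C13, C14, C15) carries its ring oxygen and the epoxide oxygen on neighbouring carbons (O1–C15H2–C14(O)–C13). Everything rests on disconnecting O1–C15 and the epoxide C14–O bond together. Both form when the ring oxygen of an oxepane (O1 bonded to C8 and C14, C15H2OTf on C14, tertiary OH on C13) shifts from C14 to C15 through an oxiranium ion that the C13 hydroxyl opens. This enlarges the ring by one atom and closes the epoxide with inversion at C14. The oxepane comes from a bromonium-initiated cyclisation of a Sharpless-derived (Z)-epoxy triene carbonate.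

Key step: step 8

Assumption (numbering): labdane numbering is used for all tricyclic compounds (decalin C1–C10, side chain C11–C16, C17 = methyl on C8).
Assumption (chemistry): bromonium transfer in step 6 is not expected to distinguish the two faces of the terminal alkene, so the diastereomer with the antipodal decalin forms alongside and is removed by chromatography; the epoxide of step 4 is the only source of absolute configuration.

Step 1
Reactants: 1 (2E,6E)-farnesyl bromide; 2 propyne
Product: 5 methyl (6E,10E)-7,11,15-trimethylhexadeca-6,10,14-trien-2-ynoate, via 1,3-dilithiopropyne 3 (not isolated), via lithium trienynide 4 (not isolated)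
Conditions: 2, n-BuLi (2 equiv), TMEDA, THF–hexane, −78 to 0 °C; then 1, −78 to −20 °C; then ClCO2Me, −78 °C
Reagents that add atoms: methyl chloroformate, COC(=O)Cl
Why: Sequential functionalisation of the propyne dianion: the propargylic carbanion of 3 alkylates the allylic bromide by SN2 without touching the E-alkenes, and the remaining lithium acetylide 4 is C-acylated by the chloroformate.

Step 2
Reactants: 5 methyl (6E,10E)-7,11,15-trimethylhexadeca-6,10,14-trien-2-ynoate
Product: 7 methyl (2Z,6E,10E)-3,7,11,15-tetramethylhexadeca-2,6,10,14-tetraenoate, via alkenylcuprate adduct 6 (not isolated)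
Conditions: Me2CuLi (from CuI, MeLi), THF, −78 °C; MeOH quench at −78 °C; aq. NH4Cl
Reagents that add atoms: lithium dimethylcuprate, [Li+].C[Cu-]C
Why: Conjugate addition of a Gilman cuprate to a 2-alkynoate is a stereospecific syn-carbocupration at −78 °C, so protonation of 6 with retention should give the (2Z)-enoate with C4 cis to the ester.

Step 3
Reactants: 7 methyl (2Z,6E,10E)-3,7,11,15-tetramethylhexadeca-2,6,10,14-tetraenoate
Product: 8 (2Z,6E,10E)-3,7,11,15-tetramethylhexadeca-2,6,10,14-tetraen-1-ol
Conditions: i-Bu2AlH (2.5 equiv), CH2Cl2, −78 to 0 °C; aq. potassium sodium tartrate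
Reagents that add atoms: none
Why: 1,2-Reduction of the conjugated ester by the aluminium hydride gives the allylic alcohol without touching the isolated alkenes or the Z geometry.

Step 4
Reactants: 8 (2Z,6E,10E)-3,7,11,15-tetramethylhexadeca-2,6,10,14-tetraen-1-ol
Product: 9 [(2R,3S)-3-methyl-3-[(3E,7E)-4,8,12-trimethyltrideca-3,7,11-trienyl]oxiran-2-yl]methanol
Conditions: Ti(OiPr)4 (0.1 equiv), D-(−)-diethyl tartrate (0.12 equiv), t-BuOOH, 4 Å sieves, CH2Cl2, −20 °C
Reagents that add atoms: tert-butyl hydroperoxide, CC(C)(C)OO
Why: Sharpless asymmetric epoxidation touches only the allylic-alcohol alkene, and the D-(−)-tartrate ligand should give the (2R,3S)-epoxide (the mirror image of the L-(+)-tartrate product of nerol-type alcohols), which sets the future C14 and C13 under reagent control.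

Step 5
Reactants: 9 [(2R,3S)-3-methyl-3-[(3E,7E)-4,8,12-trimethyltrideca-3,7,11-trienyl]oxiran-2-yl]methanol
Product: 10 tert-butyl carbonate of 9
Conditions: Boc2O, 1-methylimidazole (cat.), toluene, 0 to 23 °C
Reagents that add atoms: di-tert-butyl dicarbonate, CC(C)(C)OC(=O)OC(=O)OC(C)(C)C
Why: Nucleophile-catalysed O-acylation of the primary alcohol installs the tert-butyl carbonate that later acts as terminating nucleophile; the conditions are non-acidic, so the epoxide survives.

Step 6
Reactants: 10 tert-butyl carbonate of 9
Product: 13 (3S,5R,8R,9R,10S,13R,14R)-3-bromo-8,14-epoxylabdane-13,15-diyl carbonate, via oxiranium ion 11 (not isolated), via dioxanylium ion 12 (not isolated)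
Conditions: Et2SBr·SbCl5Br (1.1 equiv), MeNO2, −25 °C, 10 min; aq. Na2SO3/NaHCO3; chromatography to remove the diastereomer
Reagents that add atoms: bromodiethylsulfonium bromopentachloroantimonate, CC[S+](Br)CC.Cl[Sb-](Cl)(Cl)(Cl)(Cl)Br
Why: In this bromonium-induced polyene cyclisation terminated by an epoxide and a tert-butyl carbonate, Br+ goes to the terminal trisubstituted alkene and a chair–chair bicyclisation (two 6-endo closures, anti addition across both E-alkenes, hence equatorial 3-Br, trans ring fusion and axial C8 methyl) delivers the C8 cation to the epoxide oxygen on its α face through a six-membered transition state to give 11, which the Boc carbonyl oxygen opens at tertiary C13 with inversion (C14 untouched) so that the oxygen stays on C14 as an oxepane and loss of isobutene from 12 leaves the cyclic carbonate; the reagent does not select between the alkene faces, so the isomer with the antipodal decalin is separated and the epoxide centres fix the absolute configuration.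

Step 7
Reactants: 13 (3S,5R,8R,9R,10S,13R,14R)-3-bromo-8,14-epoxylabdane-13,15-diyl carbonate
Product: 14 (3S,5R,8R,9R,10S,13R,14R)-3-bromo-8,14-epoxylabdane-13,15-diol
Conditions: K2CO3 (0.2 equiv), MeOH, 23 °C
Reagents that add atoms: none
Why: Base-catalysed methanolysis (transesterification) of the cyclic carbonate frees the tertiary C13 and primary C15 hydroxyls without touching the hindered secondary bromide or any stereocentre.

Step 8
Reactants: 14 (3S,5R,8R,9R,10S,13R,14R)-3-bromo-8,14-epoxylabdane-13,15-diol
Product: 17 (3S,5R,8R,9R,10S,13R,14S)-3-bromo-8,15:13,14-diepoxylabdane (CNP0311742.2), via primary triflate 15 (not isolated), via oxiranium triflate 16 (not isolated)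
Conditions: Tf2O (1.05 equiv), 2,6-di-tert-butyl-4-methylpyridine (2.5 equiv), CH2Cl2, −78 to 0 °C
Reagents that add atoms: none
Why: The primary C15 hydroxyl is triflated in preference to the hindered tertiary C13 hydroxyl (15), and the oxepane oxygen O1, β to C15, expels triflate in a 3-exo-tet closure to the bicyclic oxiranium ion 16 (O1 bonded to C8, C14 and C15). The C13 hydroxyl, antiperiplanar to the O1–C14 bond because it entered anti in step 6, attacks C14 in a second 3-exo-tet closure that cleaves O1–C14, so O1 remains on C15 (oxepane to oxocane, one-atom ring expansion) while the C13–C14 epoxide forms and the pyridine base takes up the proton. Closest known reaction type: the rearrangement–ring expansion of 2-(sulfonyloxyalkyl)tetrahydrofurans and tetrahydropyrans through bicyclic oxonium ions (zinc acetate protocol), here with an internal hydroxyl instead of external acetate as the capturing nucleophile. C14 is the only centre that changes: SN2 inversion by the C13 oxygen turns 14R into 14S, C13 keeps its C–O bond (13R), and the cis epoxide follows from the Z geometry fixed in step 2. The step needs attack at C14 and not at C15 (secured by three- versus four-membered ring formation) and capture of 16 before its tertiary C8–O bond ionises (secured by the intramolecular, pre-aligned hydroxyl); irreversible loss of triflate pays for the strain of the eight-membered ring.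

**Compound list**

1 | (2E,6E)-farnesyl bromide | CC(C)=CCC/C(C)=C/CC/C(C)=C/CBr | starting material
2 | propyne | CC#C | starting material
3 | 1,3-dilithiopropyne | [Li]CC#C[Li] | intermediate
4 | lithium (5E,9E)-6,10,14-trimethylpentadeca-5,9,13-trien-1-ynide | CC(C)=CCC/C(C)=C/CC/C(C)=C/CCC#C[Li] | intermediate
5 | methyl (6E,10E)-7,11,15-trimethylhexadeca-6,10,14-trien-2-ynoate | CC(C)=CCC/C(C)=C/CC/C(C)=C/CCC#CC(=O)OC | intermediate
6 | lithium methyl(alkenyl)cuprate from syn-addition to 5 (Cu on C2, cis to the new C3 methyl) | CC(C)=CCC/C(C)=C/CC/C(C)=C/CC/C(C)=C(/[Cu-]C)C(=O)OC.[Li+] | intermediate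
7 | methyl (2Z,6E,10E)-3,7,11,15-tetramethylhexadeca-2,6,10,14-tetraenoate | CC(C)=CCC/C(C)=C/CC/C(C)=C/CC/C(C)=C\C(=O)OC | intermediate
8 | (2Z,6E,10E)-3,7,11,15-tetramethylhexadeca-2,6,10,14-tetraen-1-ol | CC(C)=CCC/C(C)=C/CC/C(C)=C/CC/C(C)=C\CO | intermediate
9 | [(2R,3S)-3-methyl-3-[(3E,7E)-4,8,12-trimethyltrideca-3,7,11-trienyl]oxiran-2-yl]methanol | CC(C)=CCC/C(C)=C/CC/C(C)=C/CC[C@]1(C)O[C@@H]1CO | intermediate
10 | tert-butyl carbonate of 9 | CC(C)=CCC/C(C)=C/CC/C(C)=C/CC[C@]1(C)O[C@@H]1COC(=O)OC(C)(C)C | intermediate
11 | tricyclic oxiranium ion (O bonded to C8, C13, C14; C15 OBoc), bromopentachloroantimonate salt | CC1(C)[C@@H](Br)CC[C@]2(C)[C@H]3CC[C@@]4(C)[C@@H](COC(=O)OC(C)(C)C)[O+]4[C@]3(C)CC[C@@H]12.Cl[Sb-](Cl)(Cl)(Cl)(Cl)Br | intermediate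
12 | 2-tert-butoxy-1,3-dioxan-2-ylium ion across C13/C15 on the oxepane, bromopentachloroantimonate salt | CC1(C)[C@@H](Br)CC[C@]2(C)[C@H]3CC[C@@]4(C)OC(OC(C)(C)C)=[O+]C[C@H]4O[C@]3(C)CC[C@@H]12.Cl[Sb-](Cl)(Cl)(Cl)(Cl)Br | intermediate
13 | (3S,5R,8R,9R,10S,13R,14R)-3-bromo-8,14-epoxylabdane-13,15-diyl carbonate | CC1(C)[C@@H](Br)CC[C@]2(C)[C@H]3CC[C@@]4(C)OC(=O)OC[C@H]4O[C@]3(C)CC[C@@H]12 | intermediate
14 | (3S,5R,8R,9R,10S,13R,14R)-3-bromo-8,14-epoxylabdane-13,15-diol | CC1(C)[C@@H](Br)CC[C@]2(C)[C@H]3CC[C@@](C)(O)[C@@H](CO)O[C@]3(C)CC[C@@H]12 | intermediate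
15 | 15-O-triflate of 14 | CC1(C)[C@@H](Br)CC[C@]2(C)[C@H]3CC[C@@](C)(O)[C@@H](COS(=O)(=O)C(F)(F)F)O[C@]3(C)CC[C@@H]12 | intermediate
16 | bicyclic oxiranium triflate (O bonded to C8, C14, C15; free 13-OH) | CC1(C)[C@@H](Br)CC[C@]2(C)[C@H]3CC[C@@](C)(O)[C@H]4C[O+]4[C@]3(C)CC[C@@H]12.[O-]S(=O)(=O)C(F)(F)F | intermediate
17 | (3S,5R,8R,9R,10S,13R,14S)-3-bromo-8,15:13,14-diepoxylabdane (CNP0311742.2) | CC1(C)[C@@H](Br)CC[C@]2(C)[C@H]3CC[C@@]4(C)O[C@H]4CO[C@]3(C)CC[C@@H]12 | target

Total steps: 8. Longest linear sequence: 8 steps (from 1).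

**Steps most likely to fail**

1. Step 8. The free tertiary hydroxyl may displace the triflate directly (four-membered ring closure), or the oxiranium ion may ionise at its tertiary C8–O bond and eliminate into ring B before the epoxide closes. Fallback, setting out from 14 and returning at 17: the ring expansion is run under the buffered zinc acetate protocol with an external nucleophile, and the epoxide is made afterwards with retention.
 - ClCH2SO2Cl and 2,6-lutidine (CH2Cl2, −40 °C) convert 14 into the primary chloromethanesulfonate F1.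
 - Zn(OAc)2 in AcOH–H2O at 50 °C should give, through the same oxiranium ion and acetate attack at C14 anti to the departing oxygen, the ring-expanded 14-acetoxy-oxocan-13-ol F2.
 - K2CO3/MeOH gives the syn-13,14-diol F3.
 - MeC(OMe)3/PPTS gives the cyclic orthoacetate F4, and acetyl bromide opens it with inversion to the bromo acetate F5 (bromide entry at C13 instead would converge on the same epoxide).
 - K2CO3/MeOH closes the epoxide with a second inversion, so the diol oxygens end on the face they started on, which gives 17.
 - Acetate attack at the primary C15 instead of C14 would return an unexpanded oxepane; this regiochemistry is not secured and would have to be tested.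

2. Step 6. Bromonium transfer to an internal alkene, or opening of the epoxide by the antimony Lewis acid before the C8 cation arrives, would divert the cascade; in addition half of the material is expected to go to the other diastereomer. Fallback, setting out from 10 and returning at 13: the cascade is initiated with the more terminal-selective and milder Hg(OTf)2·PhNMe2 complex (MeNO2, −20 °C, then aq. NaCl), which should give the equatorial C3 chloromercurial of the tricyclic carbonate F6 through the same cation–olefin, oxiranium and carbonate sequence. Bromodemercuration (LiBr, Br2, pyridine) should then give mainly the equatorial bromide 13; the two decalin antipodes are again separated.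

3. Step 1. SN2′ or allenyl alkylation of the dianion, or incomplete acylation of the acetylide, would give skeletal isomers that are hard to remove. Fallback, setting out from 1 and returning at 7 (steps 1 and 2 are bypassed): γ-alkylation of the dianion of methyl acetoacetate (NaH, then n-BuLi, THF, 0 °C) with 1 gives the β-keto ester F7. Tf2O with aqueous Me4NOH in toluene should give the (E)-enol triflate F8 (triflate trans to the ester). Coupling with MeMgBr catalysed by Fe(acac)3 (THF/NMP, −30 °C) replaces triflate by methyl with retention and gives 7.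

Further compounds
F1 | step 8 | (3S,5R,8R,9R,10S,13R,14R)-3-bromo-13-hydroxy-8,14-epoxylabdan-15-yl chloromethanesulfonate | CC1(C)[C@@H](Br)CC[C@]2(C)[C@H]3CC[C@@](C)(O)[C@@H](COS(=O)(=O)CCl)O[C@]3(C)CC[C@@H]12
F2 | step 8 | (3S,5R,8R,9R,10S,13R,14S)-3-bromo-13-hydroxy-8,15-epoxylabdan-14-yl acetate | CC1(C)[C@@H](Br)CC[C@]2(C)[C@H]3CC[C@@](C)(O)[C@@H](OC(C)=O)CO[C@]3(C)CC[C@@H]12
F3 | step 8 | (3S,5R,8R,9R,10S,13R,14S)-3-bromo-8,15-epoxylabdane-13,14-diol | CC1(C)[C@@H](Br)CC[C@]2(C)[C@H]3CC[C@@](C)(O)[C@@H](O)CO[C@]3(C)CC[C@@H]12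
F4 | step 8 | 13,14-O-(1-methoxyethylidene) derivative of F3 (cyclic orthoacetate) | CC1(C)[C@@H](Br)CC[C@]2(C)[C@H]3CC[C@@]4(C)OC(C)(OC)O[C@H]4CO[C@]3(C)CC[C@@H]12
F5 | step 8 | (3S,5R,8R,9R,10S,13R,14R)-3,14-dibromo-8,15-epoxylabdan-13-yl acetate | CC1(C)[C@@H](Br)CC[C@]2(C)[C@H]3CC[C@@](C)(OC(C)=O)[C@H](Br)CO[C@]3(C)CC[C@@H]12
F6 | step 6 | 3-(chloromercurio) analogue of 13 (equatorial C–Hg in place of C–Br) | CC1(C)[C@@H]([Hg]Cl)CC[C@]2(C)[C@H]3CC[C@@]4(C)OC(=O)OC[C@H]4O[C@]3(C)CC[C@@H]12
F7 | step 1 | methyl (6E,10E)-7,11,15-trimethyl-3-oxohexadeca-6,10,14-trienoate | CC(C)=CCC/C(C)=C/CC/C(C)=C/CCC(=O)CC(=O)OC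
F8 | step 1 | methyl (2E,6E,10E)-7,11,15-trimethyl-3-(trifluoromethylsulfonyloxy)hexadeca-2,6,10,14-tetraenoate | CC(C)=CCC/C(C)=C/CC/C(OS(=O)(=O)C(F)(F)F)=C\C(=O)OC
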